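**Retrosynthetic overview**
1. Target ⇒ open-chain (2Z)-2-(bromomethyl)enoate carrying a 4,5-epoxy aldehyde: a single CrCl2-mediated allylation closes the C6–C7 bond of the ten-membered ring, and the resulting alkoxide lactonises onto C12. Both esters, the cis,cis-dienoate and the ring oxirane are already in place.
2. Seco chain ⇒ C1–C2 Sonogashira union of an (E)-1,2-diiodoalkene (C7–C10, C1) with (2E)-3-methylpent-2-en-4-yn-1-ol (C2–C6, C15); then CO/MeOH at C10, cis-semireduction of C2≡C3, Sharpless epoxidation of C4=C5.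
3. Diiodide piece ⇒ Brown γ-aryloxyallylboration of 3-(trimethylsilyl)propynal (C8, C9 syn), acetate at C9, epoxy-acyl group at C8, then vinyl → aldehyde → Morita–Baylis–Hillman-type carbinol as the allyl bromide precursor.
4. Acyl side chain ⇒ Sharpless epoxidation of tiglyl alcohol, then oxidation to the acid.
5. Ring order: side-chain oxirane (step 1), ring oxirane C4–C5 (step 14), then ten-membered carbocycle and γ-lactone together in the last step (step 17).

Assumption: 3-(trimethylsilyl)prop-2-ynal and (2E)-3-methylpent-2-en-4-yn-1-ol are bought; germacrane numbering of the target (C1–C15) is used for all intermediates; 16–24 are carried as both C7 epimers, since this centre is erased in step 16.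

**Step 1**
Reactants: 1 (2E)-2-methylbut-2-en-1-ol
Product: 2 [(2R,3R)-2,3-dimethyloxiran-2-yl]methanol
Conditions: Ti(OiPr)4 (5 mol%), D-(−)-diisopropyl tartrate (6 mol%), t-BuOOH, 4 Å sieves, CH2Cl2, −20 °C
Reagents that add atoms: tert-butyl hydroperoxide, CC(C)(C)OO
Why: Sharpless asymmetric epoxidation of a primary allylic alcohol; the D-(−)-tartrate complex delivers oxygen to the alkene face that gives the (2R,3R) oxirane, so both new stereocentres are reagent-controlled.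

**Step 2**
Reactants: 2 [(2R,3R)-2,3-dimethyloxiran-2-yl]methanol
Product: 3 (2S,3R)-2,3-dimethyloxirane-2-carboxylic acid
Conditions: RuCl3 (2 mol%), NaIO4, CCl4/MeCN/H2O, rt
Reagents that add atoms: water, O
Why: RuO4-catalysed (Sharpless) oxidation of the primary alcohol to the acid through the aldehyde hydrate; the oxirane carbons are untouched (2R becomes 2S only through a priority change).

**Step 3**
Reactants: 4 1-methoxy-4-(prop-2-en-1-yloxy)benzene; 5 3-(trimethylsilyl)prop-2-ynal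
Product: 7 (3S,4S)-3-(4-methoxyphenoxy)-6-(trimethylsilyl)hex-1-en-5-yn-4-ol, via allylborane 6 (not isolated)
Conditions: s-BuLi, THF, −78 °C; (+)-Ipc2BOMe; BF3·OEt2; 5, −78 °C; then H2O2, aq. NaHCO3
Reagents that add atoms: none
Why: Brown γ-alkoxyallylboration: the (Z)-γ-aryloxyallyl borane 6 reacts through a chair Zimmerman–Traxler transition state to give the syn 1,2-diol monoether, and the isopinocampheyl groups derived from (−)-α-pinene direct attack to the re face of the ynal, which sets C9 (S) and C8 (S).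

**Step 4**
Reactants: 7 (3S,4S)-3-(4-methoxyphenoxy)-6-(trimethylsilyl)hex-1-en-5-yn-4-ol
Product: 8 (3S,4S)-3-(4-methoxyphenoxy)-6-(trimethylsilyl)hex-1-en-5-yn-4-yl acetate
Conditions: Ac2O, pyridine, DMAP (cat.), CH2Cl2, 0 °C to rt
Reagents that add atoms: acetic anhydride, CC(=O)OC(C)=O
Why: DMAP-catalysed acylation of the only free hydroxyl installs the C9 acetate without touching a stereocentre.

**Step 5**
Reactants: 8 (3S,4S)-3-(4-methoxyphenoxy)-6-(trimethylsilyl)hex-1-en-5-yn-4-yl acetate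
Product: 9 (3S,4S)-3-hydroxy-6-(trimethylsilyl)hex-1-en-5-yn-4-yl acetate
Conditions: (NH4)2Ce(NO3)6, MeCN/H2O 4:1, 0 °C
Reagents that add atoms: none
Why: Oxidative dearylation of the p-methoxyphenyl ether (arene radical cation, then quinone release) frees the C8 hydroxyl with its C–O bond, and hence its configuration, intact.

**Step 6**
Reactants: 9 (3S,4S)-3-hydroxy-6-(trimethylsilyl)hex-1-en-5-yn-4-yl acetate; 3 (2S,3R)-2,3-dimethyloxirane-2-carboxylic acid
Product: 11 (3S,4S)-4-acetoxy-6-(trimethylsilyl)hex-1-en-5-yn-3-yl (2S,3R)-2,3-dimethyloxirane-2-carboxylate, via mixed anhydride 10 (not isolated)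
Conditions: 3, 2,4,6-trichlorobenzoyl chloride, Et3N, THF, rt; then 9, DMAP, toluene, rt to 40 °C
Reagents that add atoms: none
Why: Yamaguchi esterification: DMAP transfers the hindered glycidic acyl group from mixed anhydride 10 to the C8 hydroxyl; the acid has a quaternary α-carbon and cannot epimerise.

**Step 7**
Reactants: 11 (3S,4S)-4-acetoxy-6-(trimethylsilyl)hex-1-en-5-yn-3-yl (2S,3R)-2,3-dimethyloxirane-2-carboxylate
Product: 13 (2R,3S)-3-acetoxy-1-oxo-5-(trimethylsilyl)pent-4-yn-2-yl (2S,3R)-2,3-dimethyloxirane-2-carboxylate, via diol 12 (not isolated)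
Conditions: OsO4 (2 mol%), NaIO4, 2,6-lutidine, dioxane/H2O 3:1, rt
Reagents that add atoms: NaIO4 (oxygen relayed by OsO4), [Na+].[O-]I(=O)(=O)=O
Why: Lemieux–Johnson cleavage: OsO4 dihydroxylates the only alkene (the silylalkyne is inert) and periodate cleaves diol 12 to the C7 aldehyde, which is used crude.

**Step 8**
Reactants: 13 (2R,3S)-3-acetoxy-1-oxo-5-(trimethylsilyl)pent-4-yn-2-yl (2S,3R)-2,3-dimethyloxirane-2-carboxylate; 14 methyl prop-2-ynoate
Product: 16 methyl (4S,5S)-5-acetoxy-4-{[(2S,3R)-2,3-dimethyloxiran-2-yl]carbonyloxy}-3-hydroxy-2-methylidene-7-(trimethylsilyl)hept-6-ynoate, via vinylalane 15 (not isolated)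
Conditions: 14, iBu2AlH, N-methylmorpholine N-oxide, THF, 0 °C; then 13, 0 °C; aq. KNaC4H4O6
Reagents that add atoms: none
Why: Vinylalumination: 1,4-hydroalumination of the propiolate gives α-aluminoacrylate 15, which adds to the aldehyde under non-basic conditions (no β-acetoxy elimination) to give the Morita–Baylis–Hillman-type carbinol; the new C7 centre is formed unselectively and is removed in step 16.

**Step 9**
Reactants: 16 methyl (4S,5S)-5-acetoxy-4-{[(2S,3R)-2,3-dimethyloxiran-2-yl]carbonyloxy}-3-hydroxy-2-methylidene-7-(trimethylsilyl)hept-6-ynoate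
Product: 17 methyl (4S,5S)-5-acetoxy-4-{[(2S,3R)-2,3-dimethyloxiran-2-yl]carbonyloxy}-3-hydroxy-2-methylidenehept-6-ynoate
Conditions: AgNO3 (10 mol%), acetone/H2O, rt
Reagents that add atoms: none
Why: Silver-catalysed protodesilylation of the alkynylsilane (through the silver acetylide) is neutral and leaves the three esters in place.

**Step 10**
Reactants: 17 methyl (4S,5S)-5-acetoxy-4-{[(2S,3R)-2,3-dimethyloxiran-2-yl]carbonyloxy}-3-hydroxy-2-methylidenehept-6-ynoate
Product: 18 methyl (4S,5R,6E)-5-acetoxy-4-{[(2S,3R)-2,3-dimethyloxiran-2-yl]carbonyloxy}-3-hydroxy-6,7-diiodo-2-methylidenehept-6-enoate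
Conditions: I2, CH2Cl2, rt, dark
Reagents that add atoms: iodine, II
Why: Anti addition of iodine to the terminal alkyne gives the (E)-1,2-diiodoalkene, which fixes the C10=C1 geometry (C1–I cis to C9) and differentiates the two alkenyl positions; the electron-poor acrylate does not react.

**Step 11**
Reactants: 18 methyl (4S,5R,6E)-5-acetoxy-4-{[(2S,3R)-2,3-dimethyloxiran-2-yl]carbonyloxy}-3-hydroxy-6,7-diiodo-2-methylidenehept-6-enoate; 19 (2E)-3-methylpent-2-en-4-yn-1-ol
Product: 20 methyl (4S,5R,6E,10E)-5-acetoxy-4-{[(2S,3R)-2,3-dimethyloxiran-2-yl]carbonyloxy}-3,12-dihydroxy-6-iodo-10-methyl-2-methylidenedodeca-6,10-dien-8-ynoate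
Conditions: Pd(PPh3)4 (5 mol%), CuI (10 mol%), Et3N, THF, 0 °C to rt
Reagents that add atoms: none
Why: Sonogashira coupling: oxidative addition occurs at the unhindered terminal C1–I bond rather than the internal C10–I bond next to the branched C9, and the alkene geometry is retained.

**Step 12**
Reactants: 20 methyl (4S,5R,6E,10E)-5-acetoxy-4-{[(2S,3R)-2,3-dimethyloxiran-2-yl]carbonyloxy}-3,12-dihydroxy-6-iodo-10-methyl-2-methylidenedodeca-6,10-dien-8-ynoate
Product: 21 methyl (4S,5S,6E,10E)-5-acetoxy-4-{[(2S,3R)-2,3-dimethyloxiran-2-yl]carbonyloxy}-3,12-dihydroxy-6-(methoxycarbonyl)-10-methyl-2-methylidenedodeca-6,10-dien-8-ynoate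
Conditions: PdCl2(PPh3)2 (5 mol%), CO (1 atm), MeOH (20 equiv), Et3N, DMF, 45 °C
Reagents that add atoms: carbon monoxide, [C-]#[O+]; methanol, CO
Why: Palladium-catalysed methoxycarbonylation of the alkenyl iodide (oxidative addition to zerovalent palladium, CO insertion, methanolysis) proceeds with retention, leaving CO2Me trans to C2 as in the target.

**Step 13**
Reactants: 21 methyl (4S,5S,6E,10E)-5-acetoxy-4-{[(2S,3R)-2,3-dimethyloxiran-2-yl]carbonyloxy}-3,12-dihydroxy-6-(methoxycarbonyl)-10-methyl-2-methylidenedodeca-6,10-dien-8-ynoate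
Product: 22 methyl (4S,5S,6E,8Z,10E)-5-acetoxy-4-{[(2S,3R)-2,3-dimethyloxiran-2-yl]carbonyloxy}-3,12-dihydroxy-6-(methoxycarbonyl)-10-methyl-2-methylidenedodeca-6,8,10-trienoate
Conditions: Zn dust activated with Cu(OAc)2 and AgNO3, MeOH/H2O 1:1, rt
Reagents that add atoms: none
Why: Boland-type reduction: activated zinc reduces only the triple bond flanked by two alkenes and delivers both hydrogens syn, giving the (2Z)-alkene; the esters and the side-chain oxirane are inert.

**Step 14**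
Reactants: 22 methyl (4S,5S,6E,8Z,10E)-5-acetoxy-4-{[(2S,3R)-2,3-dimethyloxiran-2-yl]carbonyloxy}-3,12-dihydroxy-6-(methoxycarbonyl)-10-methyl-2-methylidenedodeca-6,8,10-trienoate
Product: 23 methyl (4S,5S,6E,8Z)-5-acetoxy-4-{[(2S,3R)-2,3-dimethyloxiran-2-yl]carbonyloxy}-3-hydroxy-9-[(2R,3R)-3-(hydroxymethyl)-2-methyloxiran-2-yl]-6-(methoxycarbonyl)-2-methylidenenona-6,8-dienoate
Conditions: Ti(OiPr)4 (20 mol%), D-(−)-diisopropyl tartrate (24 mol%), t-BuOOH, 4 Å sieves, CH2Cl2, −20 °C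
Reagents that add atoms: tert-butyl hydroperoxide, CC(C)(C)OO
Why: Sharpless asymmetric epoxidation directed by the C6 hydroxyl; D-(−)-tartrate gives the (4R,5R) oxirane with the same facial sense as in step 1, and only the alkene of the primary allylic alcohol reacts because the C7 carbinol flanks an electron-poor acrylate.

**Step 15**
Reactants: 23 methyl (4S,5S,6E,8Z)-5-acetoxy-4-{[(2S,3R)-2,3-dimethyloxiran-2-yl]carbonyloxy}-3-hydroxy-9-[(2R,3R)-3-(hydroxymethyl)-2-methyloxiran-2-yl]-6-(methoxycarbonyl)-2-methylidenenona-6,8-dienoate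
Product: 24 methyl (4S,5S,6E,8Z)-5-acetoxy-4-{[(2S,3R)-2,3-dimethyloxiran-2-yl]carbonyloxy}-9-[(2R,3S)-3-formyl-2-methyloxiran-2-yl]-3-hydroxy-6-(methoxycarbonyl)-2-methylidenenona-6,8-dienoate
Conditions: TEMPO (10 mol%), PhI(OAc)2, CH2Cl2, rt
Reagents that add atoms: none
Why: Oxoammonium (TEMPO) oxidation is selective for the primary C6 alcohol over the hindered secondary C7 carbinol and gives the epoxy aldehyde without epimerising C5.

**Step 16**
Reactants: 24 methyl (4S,5S,6E,8Z)-5-acetoxy-4-{[(2S,3R)-2,3-dimethyloxiran-2-yl]carbonyloxy}-9-[(2R,3S)-3-formyl-2-methyloxiran-2-yl]-3-hydroxy-6-(methoxycarbonyl)-2-methylidenenona-6,8-dienoate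
Product: 25 methyl (2Z,4S,5S,6E,8Z)-5-acetoxy-2-(bromomethyl)-4-{[(2S,3R)-2,3-dimethyloxiran-2-yl]carbonyloxy}-9-[(2R,3S)-3-formyl-2-methyloxiran-2-yl]-6-(methoxycarbonyl)nona-2,6,8-trienoate
Conditions: N-bromosuccinimide, Me2S, CH2Cl2, −20 to 0 °C
Reagents that add atoms: N-bromosuccinimide, O=C1CCC(=O)N1Br
Why: Corey–Kim-type activation of the Morita–Baylis–Hillman alcohol as its alkoxysulfonium salt, followed by SN2′ attack of bromide, gives the transposed (2Z)-2-(bromomethyl)enoate and erases the C7 carbinol centre; the aldehyde and oxiranes are not attacked.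

**Step 17**
Reactants: 25 methyl (2Z,4S,5S,6E,8Z)-5-acetoxy-2-(bromomethyl)-4-{[(2S,3R)-2,3-dimethyloxiran-2-yl]carbonyloxy}-9-[(2R,3S)-3-formyl-2-methyloxiran-2-yl]-6-(methoxycarbonyl)nona-2,6,8-trienoate
Product: 28 CNP0229507.7 (methyl (4R,5R,6S,7R,8S,9S)-9-acetoxy-8-{[(2S,3R)-2,3-dimethyloxiran-2-yl]carbonyloxy}-4,5-epoxygermacra-1(10),2Z,11(13)-trien-12,6-olid-14-oate), via allylchromium 26 (not isolated), via chromium alkoxide 27 (not isolated)
Conditions: CrCl2 (8 equiv), THF/DMF 4:1, 25 added over 10 h (1 mM), 0 °C to rt; aq. KNaC4H4O6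
Reagents that add atoms: none
Why: Intramolecular Nozaki–Hiyama-type Barbier allylation followed by lactonisation: the trivalent allylchromium 26 equilibrates to its (E)-γ-substituted form and adds through a chair transition state to the epoxy aldehyde (C6/C7 anti, hence the trans-fused lactone), the aldehyde face is expected to be chosen by the ten-membered ring in formation (H5 and H6 anti, C4 methyl outside, as in closures of the parthenolide type), and chromium alkoxide 27 then closes the γ-lactone on the C12 methyl ester, so that carbocycle and lactone form in one operation and C6 (S) and C7 (R) are set last.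

**Compound list**
1 | (2E)-2-methylbut-2-en-1-ol (tiglyl alcohol) | C/C=C(\C)CO | starting material
2 | [(2R,3R)-2,3-dimethyloxiran-2-yl]methanol | OC[C@@]1(C)O[C@@H]1C | intermediate
3 | (2S,3R)-2,3-dimethyloxirane-2-carboxylic acid | OC(=O)[C@@]1(C)O[C@@H]1C | intermediate
4 | 1-methoxy-4-(prop-2-en-1-yloxy)benzene (allyl 4-methoxyphenyl ether) | C=CCOc1ccc(OC)cc1 | starting material
5 | 3-(trimethylsilyl)prop-2-ynal | O=CC#C[Si](C)(C)C | starting material
6 | [(2Z)-3-(4-methoxyphenoxy)prop-2-en-1-yl]bis[(1S,2R,3S,5S)-2,6,6-trimethylbicyclo[3.1.1]hept-3-yl]borane | COc1ccc(O/C=C\CB([C@H]2C[C@H]3C[C@@H]([C@@H]2C)C3(C)C)[C@H]2C[C@H]3C[C@@H]([C@@H]2C)C3(C)C)cc1 | intermediate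
7 | (3S,4S)-3-(4-methoxyphenoxy)-6-(trimethylsilyl)hex-1-en-5-yn-4-ol | C=C[C@H](Oc1ccc(OC)cc1)[C@@H](O)C#C[Si](C)(C)C | intermediate
8 | (3S,4S)-3-(4-methoxyphenoxy)-6-(trimethylsilyl)hex-1-en-5-yn-4-yl acetate | C=C[C@H](Oc1ccc(OC)cc1)[C@@H](OC(C)=O)C#C[Si](C)(C)C | intermediate
9 | (3S,4S)-3-hydroxy-6-(trimethylsilyl)hex-1-en-5-yn-4-yl acetate | C=C[C@H](O)[C@@H](OC(C)=O)C#C[Si](C)(C)C | intermediate
10 | (2S,3R)-2,3-dimethyloxirane-2-carboxylic 2,4,6-trichlorobenzoic anhydride | O=C(OC(=O)[C@@]1(C)O[C@@H]1C)c1c(Cl)cc(Cl)cc1Cl | intermediate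
11 | (3S,4S)-4-acetoxy-6-(trimethylsilyl)hex-1-en-5-yn-3-yl (2S,3R)-2,3-dimethyloxirane-2-carboxylate | C=C[C@H](OC(=O)[C@@]1(C)O[C@@H]1C)[C@@H](OC(C)=O)C#C[Si](C)(C)C | intermediate
12 | 1,2-diol of 11: 4-acetoxy-1,2-dihydroxy-6-(trimethylsilyl)hex-5-yn-3-yl (2S,3R)-2,3-dimethyloxirane-2-carboxylate, C3 and C4 as in 11, both C2 epimers | OCC(O)[C@H](OC(=O)[C@@]1(C)O[C@@H]1C)[C@@H](OC(C)=O)C#C[Si](C)(C)C | intermediate
13 | (2R,3S)-3-acetoxy-1-oxo-5-(trimethylsilyl)pent-4-yn-2-yl (2S,3R)-2,3-dimethyloxirane-2-carboxylate | O=C[C@H](OC(=O)[C@@]1(C)O[C@@H]1C)[C@@H](OC(C)=O)C#C[Si](C)(C)C | intermediate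
14 | methyl prop-2-ynoate (methyl propiolate) | C#CC(=O)OC | starting material
15 | methyl 2-[bis(2-methylpropyl)alumanyl]prop-2-enoate | C=C(C(=O)OC)[Al](CC(C)C)CC(C)C | intermediate
16 | methyl (4S,5S)-5-acetoxy-4-{[(2S,3R)-2,3-dimethyloxiran-2-yl]carbonyloxy}-3-hydroxy-2-methylidene-7-(trimethylsilyl)hept-6-ynoate, both C3 epimers | C=C(C(=O)OC)C(O)[C@H](OC(=O)[C@@]1(C)O[C@@H]1C)[C@@H](OC(C)=O)C#C[Si](C)(C)C | intermediate
17 | methyl (4S,5S)-5-acetoxy-4-{[(2S,3R)-2,3-dimethyloxiran-2-yl]carbonyloxy}-3-hydroxy-2-methylidenehept-6-ynoate, both C3 epimers | C=C(C(=O)OC)C(O)[C@H](OC(=O)[C@@]1(C)O[C@@H]1C)[C@@H](OC(C)=O)C#C | intermediate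
18 | methyl (4S,5R,6E)-5-acetoxy-4-{[(2S,3R)-2,3-dimethyloxiran-2-yl]carbonyloxy}-3-hydroxy-6,7-diiodo-2-methylidenehept-6-enoate, both C3 epimers | C=C(C(=O)OC)C(O)[C@H](OC(=O)[C@@]1(C)O[C@@H]1C)[C@@H](OC(C)=O)/C(I)=C\I | intermediate
19 | (2E)-3-methylpent-2-en-4-yn-1-ol | C#C/C(C)=C/CO | starting material
20 | methyl (4S,5R,6E,10E)-5-acetoxy-4-{[(2S,3R)-2,3-dimethyloxiran-2-yl]carbonyloxy}-3,12-dihydroxy-6-iodo-10-methyl-2-methylidenedodeca-6,10-dien-8-ynoate, both C3 epimers | C=C(C(=O)OC)C(O)[C@H](OC(=O)[C@@]1(C)O[C@@H]1C)[C@@H](OC(C)=O)/C(I)=C\C#C/C(C)=C/CO | intermediate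
21 | methyl (4S,5S,6E,10E)-5-acetoxy-4-{[(2S,3R)-2,3-dimethyloxiran-2-yl]carbonyloxy}-3,12-dihydroxy-6-(methoxycarbonyl)-10-methyl-2-methylidenedodeca-6,10-dien-8-ynoate, both C3 epimers | C=C(C(=O)OC)C(O)[C@H](OC(=O)[C@@]1(C)O[C@@H]1C)[C@@H](OC(C)=O)/C(C(=O)OC)=C\C#C/C(C)=C/CO | intermediate
22 | methyl (4S,5S,6E,8Z,10E)-5-acetoxy-4-{[(2S,3R)-2,3-dimethyloxiran-2-yl]carbonyloxy}-3,12-dihydroxy-6-(methoxycarbonyl)-10-methyl-2-methylidenedodeca-6,8,10-trienoate, both C3 epimers | C=C(C(=O)OC)C(O)[C@H](OC(=O)[C@@]1(C)O[C@@H]1C)[C@@H](OC(C)=O)/C(C(=O)OC)=C\C=C/C(C)=C/CO | intermediate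
23 | methyl (4S,5S,6E,8Z)-5-acetoxy-4-{[(2S,3R)-2,3-dimethyloxiran-2-yl]carbonyloxy}-3-hydroxy-9-[(2R,3R)-3-(hydroxymethyl)-2-methyloxiran-2-yl]-6-(methoxycarbonyl)-2-methylidenenona-6,8-dienoate, both C3 epimers | C=C(C(=O)OC)C(O)[C@H](OC(=O)[C@@]1(C)O[C@@H]1C)[C@@H](OC(C)=O)/C(C(=O)OC)=C\C=C/[C@@]1(C)O[C@@H]1CO | intermediate
24 | methyl (4S,5S,6E,8Z)-5-acetoxy-4-{[(2S,3R)-2,3-dimethyloxiran-2-yl]carbonyloxy}-9-[(2R,3S)-3-formyl-2-methyloxiran-2-yl]-3-hydroxy-6-(methoxycarbonyl)-2-methylidenenona-6,8-dienoate, both C3 epimers | C=C(C(=O)OC)C(O)[C@H](OC(=O)[C@@]1(C)O[C@@H]1C)[C@@H](OC(C)=O)/C(C(=O)OC)=C\C=C/[C@@]1(C)O[C@@H]1C=O | intermediate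
25 | methyl (2Z,4S,5S,6E,8Z)-5-acetoxy-2-(bromomethyl)-4-{[(2S,3R)-2,3-dimethyloxiran-2-yl]carbonyloxy}-9-[(2R,3S)-3-formyl-2-methyloxiran-2-yl]-6-(methoxycarbonyl)nona-2,6,8-trienoate | BrC/C(C(=O)OC)=C\[C@H](OC(=O)[C@@]1(C)O[C@@H]1C)[C@@H](OC(C)=O)/C(C(=O)OC)=C\C=C/[C@@]1(C)O[C@@H]1C=O | intermediate
26 | dichlorochromium allyl derived from 25 (CrCl2 in place of Br at C13, solvent ligands omitted) | Cl[Cr](Cl)C/C(C(=O)OC)=C\[C@H](OC(=O)[C@@]1(C)O[C@@H]1C)[C@@H](OC(C)=O)/C(C(=O)OC)=C\C=C/[C@@]1(C)O[C@@H]1C=O | intermediate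
27 | dichlorochromium alkoxide of the ring-closed hydroxy ester (ten-membered ring closed, C6–O–CrCl2, C11 methylidene ester, 4R,5R,6S,7R,8S,9S) | C=C(C(=O)OC)[C@@H]1[C@H](OC(=O)[C@@]2(C)O[C@@H]2C)[C@@H](OC(C)=O)/C(C(=O)OC)=C\C=C/[C@@]2(C)O[C@@H]2[C@H]1O[Cr](Cl)Cl | intermediate
28 | CNP0229507.7, methyl (4R,5R,6S,7R,8S,9S)-9-acetoxy-8-{[(2S,3R)-2,3-dimethyloxiran-2-yl]carbonyloxy}-4,5-epoxygermacra-1(10),2Z,11(13)-trien-12,6-olid-14-oate | C=C1C(=O)O[C@H]2[C@H]1[C@H](OC(=O)[C@@]1(C)O[C@@H]1C)[C@@H](OC(C)=O)/C(C(=O)OC)=C\C=C/[C@@]1(C)O[C@H]21 | target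

**Totals**
Total step count: 17. Longest linear sequence: 15 steps (steps 3 to 17, from 4 and 5 to 28).

**Three steps most likely to fail, each with one fallback**

Step 17 (ring closure and lactonisation). The risks are the face selectivity at C6 next to the oxirane, Lewis-acid damage to the vinyl oxirane by chromium salts, and 1,4-loss of the C8 carboxylate from 26 before it cyclises; the last of these is not addressed by the fallback below. The fallback sets out from 22 and comes back at 28, with the oxirane introduced last. MnO2 in CH2Cl2 oxidises only the dienylic C6 alcohol of 22 to the seco-enal F1. N-Bromosuccinimide/Me2S converts it into the bromo seco-enal F2. CrCl2 under the high-dilution conditions of step 17 closes carbocycle and lactone to the 4,5-ene lactone F3, with no oxirane present to mismatch or to open. Finally m-CPBA with NaHCO3 in CH2Cl2 at 0 °C epoxidises the only electron-rich alkene, the E-trisubstituted C4=C5 bond, from its exposed outer face to give 28; this last face selectivity is substrate-controlled and would have to be confirmed.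

Step 12 (methoxycarbonylation). The free C7 carbinol can trap the acylpalladium as a six-membered lactone, and the neighbouring C9 acetate can be lost from the alkenylpalladium. The fallback sets out from 18 and comes back at 21, masking the carbinol for the two palladium steps. Et3SiOTf and 2,6-lutidine convert 18 into the triethylsilyl ether F4. Coupling with 19 under the conditions of step 11 gives the silylated iodo dienyne F5. Carbonylation under the conditions of step 12 gives the silylated diester F6. HF·pyridine in THF at 0 °C then removes the silyl group and returns 21.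

Step 14 (epoxidation of the trienol). The alkene is deactivated by the conjugated dienoate, and the vinyl oxirane product is exposed to Ti(OiPr)4. The fallback sets out from 21 and comes back at 23, with the order of the two steps exchanged. The enynol 21 is epoxidised under the conditions of step 14 to the more robust alkynyl epoxy alcohol F7. The activated-zinc semireduction of step 13 is then carried out on F7 and gives 23 directly.

**Further compounds**
F1 | step 17 | seco-enal, methyl (4S,5S,6E,8Z,10E)-5-acetoxy-4-{[(2S,3R)-2,3-dimethyloxiran-2-yl]carbonyloxy}-3-hydroxy-6-(methoxycarbonyl)-10-methyl-2-methylidene-12-oxododeca-6,8,10-trienoate | C=C(C(=O)OC)C(O)[C@H](OC(=O)[C@@]1(C)O[C@@H]1C)[C@@H](OC(C)=O)/C(C(=O)OC)=C\C=C/C(C)=C/C=O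
F2 | step 17 | bromo seco-enal, methyl (2Z,4S,5S,6E,8Z,10E)-5-acetoxy-2-(bromomethyl)-4-{[(2S,3R)-2,3-dimethyloxiran-2-yl]carbonyloxy}-6-(methoxycarbonyl)-10-methyl-12-oxododeca-2,6,8,10-tetraenoate | BrC/C(C(=O)OC)=C\[C@H](OC(=O)[C@@]1(C)O[C@@H]1C)[C@@H](OC(C)=O)/C(C(=O)OC)=C\C=C/C(C)=C/C=O
F3 | step 17 | 4,5-ene lactone, the (4E)-4,5-alkene in place of the ring oxirane of 28 | C=C1C(=O)O[C@H]2[C@H]1[C@H](OC(=O)[C@@]1(C)O[C@@H]1C)[C@@H](OC(C)=O)/C(C(=O)OC)=C\C=C/C(C)=C/2
F4 | step 12 | triethylsilyl ether of 18 at the C3 hydroxyl | C=C(C(=O)OC)C(O[Si](CC)(CC)CC)[C@H](OC(=O)[C@@]1(C)O[C@@H]1C)[C@@H](OC(C)=O)/C(I)=C\I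
F5 | step 12 | silylated iodo dienyne, the C3 triethylsilyl ether of 20 | C=C(C(=O)OC)C(O[Si](CC)(CC)CC)[C@H](OC(=O)[C@@]1(C)O[C@@H]1C)[C@@H](OC(C)=O)/C(I)=C\C#C/C(C)=C/CO
F6 | step 12 | silylated diester, the C3 triethylsilyl ether of 21 | C=C(C(=O)OC)C(O[Si](CC)(CC)CC)[C@H](OC(=O)[C@@]1(C)O[C@@H]1C)[C@@H](OC(C)=O)/C(C(=O)OC)=C\C#C/C(C)=C/CO
F7 | step 14 | alkynyl epoxy alcohol, methyl (4S,5S,6E)-5-acetoxy-4-{[(2S,3R)-2,3-dimethyloxiran-2-yl]carbonyloxy}-3-hydroxy-9-[(2R,3R)-3-(hydroxymethyl)-2-methyloxiran-2-yl]-6-(methoxycarbonyl)-2-methylidenenon-6-en-8-ynoate | C=C(C(=O)OC)C(O)[C@H](OC(=O)[C@@]1(C)O[C@@H]1C)[C@@H](OC(C)=O)/C(C(=O)OC)=C\C#C[C@@]1(C)O[C@@H]1CO
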